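The vessel was closed, stirred and held at one temperature, and two earlier runs had been made in it, with equal reagent and initiator but different substrate.

all flasks: reagent 0.255 M; initiator 8.5 mM

| flask | substrate | remark | time |
|---|---|---|---|
| south | 0.055 M | run made earlier |  |
| north-west | 0.45 M | run made earlier |  |
| summer | 0.080 M |  | 6.0 h |
| dawn | 0.15 M |  | 6.0 h |
| dusk | 0.30 M |  | 6.0 h |
| autumn | 0.60 M |  | 6.0 h |

| run | time / h | target / % |
|---|---|---|
| south | 0.833 | 77.0 |
| south | 2.00 | 98.9 |
| south | 4.00 | 96.6 |
| south | 6.00 | 98.2 |
| north-west | 1.50 | 17.2 |
| north-west | 3.00 | 25.3 |
| north-west | 5.00 | 27.1 |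
| north-west | 6.00 | 26.2 |

(each reading ± 1 percentage point)

- "hardly changes" means that all values lie within two and a half points (for a concentration: within two and a half percent of the largest)

1. [target] at the end for summer, dawn, dusk, autumn, in this order
2. the shape of the row from first to last (hardly changes / falls, then rises / falls all the way / rises, then falls / rises all the way)

I began with the making rate: the first south reading gave 0.0508 M h⁻¹ of target. At that rate I reckoned the reagent charge lasted 5.02 h, less than the 6.0 h asked.

In the north-west run, target rose by 0.0365 M between 1.50 h and 3.00 h, but the making rate gave 0.0763 M, so 0.0398 M had gone. I supposed that target was lost to substrate, one for one. Over that stretch target averaged 0.0956 M and substrate 0.316 M. That gave 0.879 M⁻¹ h⁻¹ for the loss constant, a second-order rate constant: the share of target lost per hour for each molar of substrate.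

For autumn I took substrate as 0.345 M, the charge less the reagent charge. Target then climbed towards the ceiling where making equals loss, 0.168 M, and reached 0.131 M when the reagent ended. The last 0.980 h of loss left 0.0972 M.

For dusk, if reagent and substrate both ended, made plus lost equalled the substrate charge, which left 0.210 M of target. Summer and dawn held less substrate than reagent, so I put them near their charges. My row therefore rose to dusk and fell by autumn.

The weakest link was the making rate, taken from one reading. The first north-west reading gave 0.0516 M h⁻¹ of target after loss; adding the loss back, with target at 0.0387 M on average and substrate at its charge, made 0.0669 M h⁻¹, faster than the south value. With that rate and my loss constant unchanged, autumn came to 0.0778 M, still below my dusk figure, so the shape of my row held.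

The forecast differed from my row. It gave 0.079 M, 0.12 M, 0.12 M and 0.12 M, a row that rises all the way, on the ground that “Something other than substrate has run out”.

    2 second chain carrier → ended chains B (k = 7.00 × 10⁶ M⁻¹ s⁻¹)
    reagent + first chain carrier → target + second chain carrier (k = 24000 M⁻¹ s⁻¹)
    initiator → 2 initiating radical (k = 8.00 × 10⁻⁴ h⁻¹)
    substrate + target → side product (k = 0.970 M⁻¹ h⁻¹)
    substrate + initiating radical → capped initiator + first chain carrier (k = 3.40 × 10⁵ M⁻¹ s⁻¹)
    substrate + second chain carrier → by-product + first chain carrier (k = 41000 M⁻¹ s⁻¹)
    2 first chain carrier → ended chains A (k = 1.00 × 10⁸ M⁻¹ s⁻¹)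

The flask gave 0.0767 M, 0.133 M, 0.170 M and 0.0770 M, a row that rises, then falls, turning at 0.26 M of substrate. With the passing of substrate and target into side product switched off, autumn held 0.228 M of target, more than the 0.0770 M it really held. On the 36.8% of substrate left in autumn, my loss constant gives target a life of 5.15 h, and autumn target stood at 0.0788% after 60.0 h. On the 5.00% left in dusk it gives 75.9 h, and dusk target stood at 60.2% after 60.0 h.

(The runs come from a simulation for an exercise; noise was put on by code.)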